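**Plan**

- Cuts: after removal of nineteen O-methyl groups, the two ring C (C4)–O–ring D ethers are cut first. The two ring B–O–C1 (ring C) ethers follow, and last the ring A–O–ring B ether and the ring D–ring E biaryl bond.
- Enabling feature: in each ring C, the carbon C1 that holds the oxygen from ring B sits between the hydroxylated carbons C2 and C6. This array is C2 of a cyclohexane-1,3-dione, so ring C can enter as a 2-diazo-1,3-dione and O–C1 can be made by carbenoid insertion into a ring B hydroxyl.
- Forward order: ring A is joined to ring B and the two bromines of ring B become hydroxyls. Both future rings C are then attached as saturated diones in one operation, aromatised, borylated at C4 and coupled with two ring D–E biaryl phenols. Global demethylation ends the route.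
- No ring is made by cyclisation. All eight six-membered rings are bought as carbocycles, and rings C only pass from cyclohexanedione to arene.
- Stereochemistry: the target has no stereocentre, and each biaryl axis carries the symmetric ring E. No atropisomers exist and nothing has to be controlled.

Key step: step 5

Remark: the insertion product is written as its bis-enol. The two enol forms of each dione ring are degenerate, so one structure describes it.

**Route**

Step 1
Reactants: 1 2,6-dibromo-4-methoxyphenol; 2 (3,5-dimethoxyphenyl)boronic acid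
Product: 3 1,3-dibromo-2-(3,5-dimethoxyphenoxy)-5-methoxybenzene
Conditions: 2 (2 equiv), Cu(OAc)2 (2 equiv), pyridine (5 equiv), 4 Å MS, CH2Cl2, dry air, rt
Reagents that add atoms: none
Why: The Chan–Lam coupling forms the ether at room temperature by reductive elimination from a trivalent copper aryl phenoxide, leaves aryl bromides untouched, is established for 2,6-dihalophenols, and here uses a boronic acid without ortho substituents.

Step 2
Reactants: 3 1,3-dibromo-2-(3,5-dimethoxyphenoxy)-5-methoxybenzene
Product: 4 2,2'-[2-(3,5-dimethoxyphenoxy)-5-methoxy-1,3-phenylene]bis(4,4,5,5-tetramethyl-1,3,2-dioxaborolane)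
Conditions: B2pin2 (3 equiv), Pd(dppf)Cl2 (8 mol%), KOAc (6 equiv), 1,4-dioxane, 85 °C, Ar
Reagents that add atoms: bis(pinacolato)diboron, CC1(C)OB(OC1(C)C)B1OC(C)(C)C(C)(C)O1
Why: In this Miyaura borylation each C–Br bond has only one ortho substituent, acetate activates the arylpalladium bromide for transmetalation without triggering Suzuki coupling, and at this temperature borylation should outrun direct arylation onto ring A.

Step 3
Reactants: 4 2,2'-[2-(3,5-dimethoxyphenoxy)-5-methoxy-1,3-phenylene]bis(4,4,5,5-tetramethyl-1,3,2-dioxaborolane)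
Product: 5 2-(3,5-dimethoxyphenoxy)-5-methoxybenzene-1,3-diol
Conditions: 30% H2O2, 2 M NaOH, THF, 0 °C to rt; then 1 M HCl to pH 4
Reagents that add atoms: hydrogen peroxide, OO
Why: In this boronate oxidation hydroperoxide adds to boron and the aryl group migrates to oxygen at the same carbon, so both hydroxyls appear where the bromines stood, and two meta-related hydroxyls cannot pass to a quinone.

Step 4
Reactants: 6 cyclohexane-1,3-dione
Product: 7 2-diazocyclohexane-1,3-dione
Conditions: 4-acetamidobenzenesulfonyl azide (1.05 equiv), Et3N (1.1 equiv), MeCN, 0 °C to rt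
Reagents that add atoms: 4-acetamidobenzenesulfonyl azide, CC(=O)Nc1ccc(cc1)S(=O)(=O)N=[N+]=[N-]
Why: In this Regitz diazo transfer the ammonium enolate of the dione attacks the terminal azide nitrogen and the triazene collapses to the stabilised diazo dione and the sulfonamide.

Step 5
Reactants: 5 2-(3,5-dimethoxyphenoxy)-5-methoxybenzene-1,3-diol; 7 2-diazocyclohexane-1,3-dione (two molecules incorporated)
Product: 8 2,2'-{[2-(3,5-dimethoxyphenoxy)-5-methoxy-1,3-phenylene]bis(oxy)}bis(3-hydroxycyclohex-2-en-1-one)
Conditions: Rh2(OAc)4 (2 mol%), PhF, 80 °C, Ar; 7 (2.6 equiv) in PhF added by syringe pump over 6 h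
Reagents that add atoms: none
Why: Rh2(OAc)4 expels N2 from 7 to give an electrophilic rhodium carbenoid flanked by two carbonyls, a phenolic oxygen of 5 attacks it to form an oxonium ylide, and a proton shift releases the catalyst and the 2-aryloxy dione, which rests as its enol. This is the established rhodium-carbenoid O–H insertion of phenols with cyclic 2-diazo-1,3-diketones, run twice on one substrate. No ring closes and no stereocentre arises, because C1 of each new ring is sp2 in the enol. The electrophile is small and the attacked carbon is not yet part of an arene, so the aryloxy group beside each hydroxyl costs far less than in a metal-mediated coupling with a 2,6-dialkoxyaryl partner, and the two carbonyls are the later C2 and C6 hydroxyls of ring C. The step needs O–H insertion at the phenols to beat aromatic substitution or cyclopropanation on the electron-rich rings A and B and insertion into the enol O–H of the product. Fast ylide formation at the more nucleophilic phenol oxygen, the low carbenoid concentration from slow addition and the inert solvent fluorobenzene should secure this.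

Step 6
Reactants: 8 2,2'-{[2-(3,5-dimethoxyphenoxy)-5-methoxy-1,3-phenylene]bis(oxy)}bis(3-hydroxycyclohex-2-en-1-one)
Product: 9 1,3-bis(2,6-dimethoxyphenoxy)-2-(3,5-dimethoxyphenoxy)-5-methoxybenzene
Conditions: I2 (5 equiv), MeOH, reflux, dark; aq Na2S2O3 work-up
Reagents that add atoms: methanol, CO
Why: In this iodine–methanol oxidative aromatisation of cyclohexane-1,3-diones, HI formed in situ turns each enolised dione into its methyl dienol ether, iodination and loss of HI give the resorcinol dimethyl ether, and the accumulating HI keeps iodination of rings A and B reversible.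

Step 7
Reactants: 9 1,3-bis(2,6-dimethoxyphenoxy)-2-(3,5-dimethoxyphenoxy)-5-methoxybenzene
Product: 10 1,3-bis[2,6-dimethoxy-4-(4,4,5,5-tetramethyl-1,3,2-dioxaborolan-2-yl)phenoxy]-2-(3,5-dimethoxyphenoxy)-5-methoxybenzene
Conditions: [Ir(cod)(OMe)]2 (3 mol%), 4,4'-di-tert-butyl-2,2'-bipyridine (6 mol%), B2pin2 (3 equiv), THF, 80 °C, sealed tube, Ar
Reagents that add atoms: bis(pinacolato)diboron, CC1(C)OB(OC1(C)C)B1OC(C)(C)C(C)(C)O1
Why: Iridium-catalysed aromatic C–H borylation is sterically governed, every C–H of rings A and B lies between two oxygen substituents and C3–H and C5–H of rings C are ortho to methoxy, so only C4–H of each ring C is open to the trisboryl iridium species.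

Step 8
Reactants: 10 1,3-bis[2,6-dimethoxy-4-(4,4,5,5-tetramethyl-1,3,2-dioxaborolan-2-yl)phenoxy]-2-(3,5-dimethoxyphenoxy)-5-methoxybenzene
Product: 11 {[2-(3,5-dimethoxyphenoxy)-5-methoxy-1,3-phenylene]bis[oxy(3,5-dimethoxy-4,1-phenylene)]}diboronic acid
Conditions: NaIO4 (6 equiv), THF/H2O 4:1, rt; then 1 M HCl, rt
Reagents that add atoms: water, O
Why: In this oxidative pinacol ester hydrolysis periodate cleaves the released diol and so drives the reversible hydrolysis to the free boronic acid, which transmetalates to copper far better than the ester, and no group of 10 is sensitive to periodate.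

Step 9
Reactants: 12 1,3,5-trimethoxybenzene
Product: 13 2-iodo-1,3,5-trimethoxybenzene
Conditions: NIS (1.0 equiv), MeCN, 0 °C to rt, dark
Reagents that add atoms: N-iodosuccinimide, O=C1CCC(=O)N1I
Why: This electrophilic aromatic iodination meets three equivalent, triply activated positions, and the first iodine hinders and deactivates the ring enough for one equivalent of reagent to stop at the monoiodide.

Step 10
Reactants: 13 2-iodo-1,3,5-trimethoxybenzene (two molecules)
Product: 14 2,2',4,4',6,6'-hexamethoxy-1,1'-biphenyl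
Conditions: activated Cu bronze (4 equiv), neat, 230 °C, Ar
Reagents that add atoms: none
Why: The classical Ullmann biaryl synthesis couples di-ortho-alkoxy aryl iodides through arylcopper intermediates, and a homocoupling avoids any cross-selectivity problem in making the tetra-ortho-substituted axis.

Step 11
Reactants: 14 2,2',4,4',6,6'-hexamethoxy-1,1'-biphenyl
Product: 17 2,2',4,4',6,6'-hexamethoxybiphenyl-3-ol, via aryllithium 15 (not isolated), via lithium aryltrimethoxyborate 16 (not isolated)
Conditions: n-BuLi (0.9 equiv), TMEDA (0.9 equiv), THF, 0 °C to rt; B(OMe)3 (1.5 equiv), −78 °C to rt; AcOH, 30% H2O2, 0 °C to rt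
Reagents that add atoms: n-butyllithium (lithium of 15), [Li]CCCC; trimethyl borate (boron unit of 16), COB(OC)OC; hydrogen peroxide (oxygen of 17), OO
Why: Directed ortho-metalation removes a C–H between two methoxy groups (all four such positions are equivalent), borate capture and oxidation put the hydroxyl there, a deficit of base limits dilithiation, and the phenol is separated from recovered 14 by extraction into aqueous NaOH.

Step 12
Reactants: 11 {[2-(3,5-dimethoxyphenoxy)-5-methoxy-1,3-phenylene]bis[oxy(3,5-dimethoxy-4,1-phenylene)]}diboronic acid; 17 2,2',4,4',6,6'-hexamethoxybiphenyl-3-ol (two molecules incorporated)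
Product: 18 2-(3,5-dimethoxyphenoxy)-1,3-bis{4-[(2,2',4,4',6,6'-hexamethoxybiphenyl-3-yl)oxy]-2,6-dimethoxyphenoxy}-5-methoxybenzene
Conditions: 17 (3 equiv), Cu(OAc)2 (4 equiv), pyridine (10 equiv), 4 Å MS, CH2Cl2, dry air, rt, 48 h
Reagents that add atoms: none
Why: This double Chan–Lam coupling places all the steric load on the phenol, a partner class (2,6-disubstituted phenols) known to be arylated under these conditions, while both boron atoms sit at C4 of rings C with hydrogen on either side.

Step 13
Reactants: 18 2-(3,5-dimethoxyphenoxy)-1,3-bis{4-[(2,2',4,4',6,6'-hexamethoxybiphenyl-3-yl)oxy]-2,6-dimethoxyphenoxy}-5-methoxybenzene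
Product: 19 CNP0227063.0, 4-(3,5-dihydroxyphenoxy)-3,5-bis{2,6-dihydroxy-4-[(2,2',4,4',6,6'-hexahydroxybiphenyl-3-yl)oxy]phenoxy}phenol
Conditions: BBr3 (40 equiv), CH2Cl2, −78 °C to rt, Ar; ice-water quench; EtOAc extraction, Sephadex LH-20, all under Ar
Reagents that add atoms: none
Why: In this Lewis-acid aryl methyl ether cleavage BBr3 binds each methoxy oxygen and bromide attacks the methyl carbon, whereas the diaryl ether and biaryl bonds offer no sp3 carbon and should survive.

**Compound list**

1 | 2,6-dibromo-4-methoxyphenol | COc1cc(Br)c(O)c(Br)c1 | starting material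
2 | (3,5-dimethoxyphenyl)boronic acid | COc1cc(OC)cc(B(O)O)c1 | starting material
3 | 1,3-dibromo-2-(3,5-dimethoxyphenoxy)-5-methoxybenzene | COc1cc(OC)cc(Oc2c(Br)cc(OC)cc2Br)c1 | intermediate
4 | 2,2'-[2-(3,5-dimethoxyphenoxy)-5-methoxy-1,3-phenylene]bis(4,4,5,5-tetramethyl-1,3,2-dioxaborolane) | COc1cc(OC)cc(Oc2c(B3OC(C)(C)C(C)(C)O3)cc(OC)cc2B2OC(C)(C)C(C)(C)O2)c1 | intermediate
5 | 2-(3,5-dimethoxyphenoxy)-5-methoxybenzene-1,3-diol | COc1cc(OC)cc(Oc2c(O)cc(OC)cc2O)c1 | intermediate
6 | cyclohexane-1,3-dione | O=C1CCCC(=O)C1 | starting material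
7 | 2-diazocyclohexane-1,3-dione | [N-]=[N+]=C1C(=O)CCCC1=O | intermediate
8 | 2,2'-{[2-(3,5-dimethoxyphenoxy)-5-methoxy-1,3-phenylene]bis(oxy)}bis(3-hydroxycyclohex-2-en-1-one) | COc1cc(OC)cc(Oc2c(OC3=C(O)CCCC3=O)cc(OC)cc2OC2=C(O)CCCC2=O)c1 | intermediate
9 | 1,3-bis(2,6-dimethoxyphenoxy)-2-(3,5-dimethoxyphenoxy)-5-methoxybenzene | COc1cc(OC)cc(Oc2c(Oc3c(OC)cccc3OC)cc(OC)cc2Oc2c(OC)cccc2OC)c1 | intermediate
10 | 1,3-bis[2,6-dimethoxy-4-(4,4,5,5-tetramethyl-1,3,2-dioxaborolan-2-yl)phenoxy]-2-(3,5-dimethoxyphenoxy)-5-methoxybenzene | COc1cc(OC)cc(Oc2c(Oc3c(OC)cc(B4OC(C)(C)C(C)(C)O4)cc3OC)cc(OC)cc2Oc2c(OC)cc(B3OC(C)(C)C(C)(C)O3)cc2OC)c1 | intermediate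
11 | {[2-(3,5-dimethoxyphenoxy)-5-methoxy-1,3-phenylene]bis[oxy(3,5-dimethoxy-4,1-phenylene)]}diboronic acid | COc1cc(OC)cc(Oc2c(Oc3c(OC)cc(B(O)O)cc3OC)cc(OC)cc2Oc2c(OC)cc(B(O)O)cc2OC)c1 | intermediate
12 | 1,3,5-trimethoxybenzene | COc1cc(OC)cc(OC)c1 | starting material
13 | 2-iodo-1,3,5-trimethoxybenzene | COc1cc(OC)c(I)c(OC)c1 | intermediate
14 | 2,2',4,4',6,6'-hexamethoxy-1,1'-biphenyl | COc1cc(OC)c(-c2c(OC)cc(OC)cc2OC)c(OC)c1 | intermediate
15 | 3-lithio-2,2',4,4',6,6'-hexamethoxybiphenyl (aryllithium) | [Li]c1c(OC)cc(OC)c(-c2c(OC)cc(OC)cc2OC)c1OC | intermediate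
16 | lithium trimethoxy(2,2',4,4',6,6'-hexamethoxybiphenyl-3-yl)borate | [Li+].CO[B-](OC)(OC)c1c(OC)cc(OC)c(-c2c(OC)cc(OC)cc2OC)c1OC | intermediate
17 | 2,2',4,4',6,6'-hexamethoxybiphenyl-3-ol | COc1cc(OC)c(-c2c(OC)cc(OC)cc2OC)c(OC)c1O | intermediate
18 | 2-(3,5-dimethoxyphenoxy)-1,3-bis{4-[(2,2',4,4',6,6'-hexamethoxybiphenyl-3-yl)oxy]-2,6-dimethoxyphenoxy}-5-methoxybenzene (nonadeca-O-methyl ether of the target) | COc1cc(OC)cc(Oc2c(Oc3c(OC)cc(Oc4c(OC)cc(OC)c(-c5c(OC)cc(OC)cc5OC)c4OC)cc3OC)cc(OC)cc2Oc2c(OC)cc(Oc3c(OC)cc(OC)c(-c4c(OC)cc(OC)cc4OC)c3OC)cc2OC)c1 | intermediate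
19 | CNP0227063.0, 4-(3,5-dihydroxyphenoxy)-3,5-bis{2,6-dihydroxy-4-[(2,2',4,4',6,6'-hexahydroxybiphenyl-3-yl)oxy]phenoxy}phenol | Oc1cc(O)cc(Oc2c(Oc3c(O)cc(Oc4c(O)cc(O)c(-c5c(O)cc(O)cc5O)c4O)cc3O)cc(O)cc2Oc2c(O)cc(Oc3c(O)cc(O)c(-c4c(O)cc(O)cc4O)c3O)cc2O)c1 | target

**Step count**

Total step count: 13.
Longest linear sequence: 9 steps (1, 2, 3, 5, 6, 7, 8, 12, 13), starting from 1.

**Steps most likely to fail**

Step 12 is the most exposed.
- What may go wrong: exchange of the phenoxide, flanked by two methoxy groups, onto copper is slow. Protodeboronation, oxidative hydroxylation of the C–B bonds, stalling after the first coupling, and oxidation of the very electron-rich phenol by divalent copper and air can all take over. The boron partner is also the limiting component here.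
- Fallback: it sets out from 10. Each boronate is replaced by iodine with nucleophilic iodide at copper (CuI, 1,10-phenanthroline, KI, MeOH/H2O, air, 80 °C), which avoids an electrophilic iodine reagent that would attack ring A. This gives 1,3-bis(4-iodo-2,6-dimethoxyphenoxy)-2-(3,5-dimethoxyphenoxy)-5-methoxybenzene F1. An Ullmann ether synthesis under argon with excess 17 (CuI, picolinic acid, K3PO4, DMSO, 100 °C) works without any oxidant and comes back to the route at 18.

Step 5 is next.
- What may go wrong: the second insertion may lag. The carbenoid may be drained by insertion into the acidic enol O–H of the product, by electrophilic attack on ring A, or by Wolff rearrangement and dimerisation.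
- Fallback: it sets out from 3 and forms the same two O–C1 bonds with an aromatic ring C donor. A double Ullmann ether synthesis with purchased 2,6-dimethoxyphenol is used (CuI, picolinic acid, K3PO4, DMSO, 110 °C, Ar). This path should be slowed by the crowding of three neighbouring aryloxy groups, but it rests on known hindered diaryl ether couplings and comes back at 9. No compound outside the list arises on it (entry F0).

Step 6 is third.
- What may go wrong: the HI set free may promote cyclodehydration of an aryloxy dione onto the nucleophilic C–H of ring B (furan closure). The second O-methylation of a ring may stay incomplete, and ring A may be iodinated.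
- Fallback: it sets out from 8 and avoids acid throughout.
  - O-Methylation of both vinylogous acids (Me2SO4, K2CO3, acetone) gives 2,2'-{[2-(3,5-dimethoxyphenoxy)-5-methoxy-1,3-phenylene]bis(oxy)}bis(3-methoxycyclohex-2-en-1-one) F2.
  - Kinetic deprotonation at C6 of each enone and selenenylation (LDA, THF, −78 °C; PhSeBr) gives the bis(6-phenylselanyl) derivative F3.
  - Oxidation (H2O2, pyridine, CH2Cl2, 0 °C) triggers selenoxide syn-elimination. The cross-conjugated dienones tautomerise to 2,2'-{[2-(3,5-dimethoxyphenoxy)-5-methoxy-1,3-phenylene]bis(oxy)}bis(3-methoxyphenol) F4.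
  - Methylation (MeI, K2CO3, DMF) comes back to the route at 9.

**Further compounds**

F1 | step 12 | 1,3-bis(4-iodo-2,6-dimethoxyphenoxy)-2-(3,5-dimethoxyphenoxy)-5-methoxybenzene | COc1cc(OC)cc(Oc2c(Oc3c(OC)cc(I)cc3OC)cc(OC)cc2Oc2c(OC)cc(I)cc2OC)c1
F0 | step 5 | none | none
F2 | step 6 | 2,2'-{[2-(3,5-dimethoxyphenoxy)-5-methoxy-1,3-phenylene]bis(oxy)}bis(3-methoxycyclohex-2-en-1-one) | COc1cc(OC)cc(Oc2c(OC3=C(OC)CCCC3=O)cc(OC)cc2OC2=C(OC)CCCC2=O)c1
F3 | step 6 | 2,2'-{[2-(3,5-dimethoxyphenoxy)-5-methoxy-1,3-phenylene]bis(oxy)}bis[3-methoxy-6-(phenylselanyl)cyclohex-2-en-1-one] (mixture of diastereomers, both centres lost in the next operation) | COc1cc(OC)cc(Oc2c(OC3=C(OC)CCC([Se]c4ccccc4)C3=O)cc(OC)cc2OC2=C(OC)CCC([Se]c3ccccc3)C2=O)c1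
F4 | step 6 | 2,2'-{[2-(3,5-dimethoxyphenoxy)-5-methoxy-1,3-phenylene]bis(oxy)}bis(3-methoxyphenol) | COc1cc(OC)cc(Oc2c(Oc3c(O)cccc3OC)cc(OC)cc2Oc2c(O)cccc2OC)c1
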